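**Retrosynthetic overview**
1. Final steps: O‑sulfation of the primary alcohol; before that, the N‑isopentyl unsaturated lactam (made separately by ring‑closing metathesis, then α‑brominated) is joined to a terminal alkene by B‑alkyl Suzuki coupling.
2. Key C–C bond: the side‑chain stereocentre is joined to the CH2 leading to the decalin by an intermolecular Evans boron aldol between a decalin acetaldehyde and an (R)‑benzyloxazolidinone pent‑4‑enoyl imide. The imide carbonyl becomes the CH2OH carbon, and the aldol hydroxyl is then removed (Barton–McCombie).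
3. Decalin aldehyde: ring A is closed by intramolecular McMurry coupling of a keto aldehyde, which also places the trisubstituted alkene.
4. Ring B comes from (R)‑pulegone: cuprate addition (gem‑dimethyl carbon), trans equilibration (ring‑fusion CH), then methylation and bromoacetate alkylation (quaternary carbon).
5. Ring order: ring B (chiral pool) → ring A (McMurry) → lactam ring (metathesis, on a separate fragment).

Assumption: the target is made as the free hydrogen sulfate exactly as drawn (no counter‑ion).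
Abbreviation: Dec = (1R,2R,4aS)‑1,2,5,5‑tetramethyl‑1,2,3,4,4a,5,6,7‑octahydronaphthalen‑1‑yl (C1 quaternary, C2 CH–Me, C4a ring‑fusion CH, C5 CMe2, C8=C8a alkene).

**Route**

Step 1
Reactants: 1 (R)‑(+)‑pulegone
Product: 3 (5R)‑5‑methyl‑2‑(2‑methylhex‑5‑en‑2‑yl)cyclohexan‑1‑one (C2 epimer mixture), via bromomagnesium enolate 2 (not isolated)
Conditions: but‑3‑enylmagnesium bromide (1.5 equiv), CuBr·SMe2 (10 mol%), THF, −20 → 0 °C; 1 M aq. HCl
Reagents that add atoms: but‑3‑enylmagnesium bromide, C=CCC[Mg]Br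
Why: Copper‑catalysed conjugate addition of a primary Grignard reagent to the s‑cis enone of pulegone builds the gem‑dimethyl quaternary carbon and leaves the ring methyl stereocentre untouched.

Step 2
Reactants: 3 (5R)‑5‑methyl‑2‑(2‑methylhex‑5‑en‑2‑yl)cyclohexan‑1‑one (C2 epimer mixture)
Product: 4 (2S,5R)‑5‑methyl‑2‑(2‑methylhex‑5‑en‑2‑yl)cyclohexan‑1‑one
Conditions: KOH, EtOH–H2O, reflux, 3 h; chromatography, minor cis epimer recycled
Reagents that add atoms: none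
Why: Base‑mediated epimerisation through the enolate (thermodynamic control) puts the bulky tert‑alkyl group and the ring methyl both equatorial, so the trans (menthone‑type, 2S) isomer dominates about 6:1 and fixes the future ring‑fusion CH.

Step 3
Reactants: 4 (2S,5R)‑5‑methyl‑2‑(2‑methylhex‑5‑en‑2‑yl)cyclohexan‑1‑one
Product: 6 (2S,5R)‑5,6‑dimethyl‑2‑(2‑methylhex‑5‑en‑2‑yl)cyclohexan‑1‑one (C6 epimer mixture), via lithium enolate 5 (not isolated)
Conditions: LiN(iPr)2 (commercial solution, 1.1 equiv), THF, −78 °C; MeI, −78 → 0 °C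
Reagents that add atoms: iodomethane, CI
Why: Kinetic deprotonation occurs only at the unhindered CH2 (the other α‑H is neopentylic), so this enolate alkylation puts the methyl on the carbon that will become quaternary, and the configuration of the new centre is irrelevant because it is re‑enolised in the next step.

Step 4
Reactants: 6 (2S,5R)‑5,6‑dimethyl‑2‑(2‑methylhex‑5‑en‑2‑yl)cyclohexan‑1‑one (C6 epimer mixture)
Product: 8 tert‑butyl 2‑[(1R,3S,6R)‑1,6‑dimethyl‑3‑(2‑methylhex‑5‑en‑2‑yl)‑2‑oxocyclohexyl]acetate, via lithium enolate 7 (not isolated)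
Conditions: LiN(iPr)2 (commercial solution, 1.2 equiv), THF, −78 → 0 °C; DMPU, BrCH2CO2t‑Bu, −78 → −20 °C
Reagents that add atoms: tert‑butyl bromoacetate, CC(C)(C)OC(=O)CBr
Why: Enolate alkylation of the tetrasubstituted enolate (the other α‑H is shielded by the adjacent quaternary carbon) is expected to go by axial attack on the face opposite the large tert‑alkyl group at the other α‑carbon, giving the 2,6‑trans product and hence the (1R) quaternary centre with CH2CO2t‑Bu cis to the neighbouring ring methyl.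

Step 5
Reactants: 8 tert‑butyl 2‑[(1R,3S,6R)‑1,6‑dimethyl‑3‑(2‑methylhex‑5‑en‑2‑yl)‑2‑oxocyclohexyl]acetate
Product: 10 tert‑butyl 2‑[(1R,3S,6R)‑1,6‑dimethyl‑3‑(2‑methyl‑5‑oxopentan‑2‑yl)‑2‑oxocyclohexyl]acetate, via secondary ozonide 9 (not isolated)
Conditions: O3, CH2Cl2, −78 °C; PPh3, −78 °C → rt
Reagents that add atoms: ozone, [O-][O+]=O
Why: Ozonolysis with reductive work‑up cleaves the only alkene to the aldehyde under neutral conditions that leave the epimerisable α‑CH of the ketone and the ester untouched.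

Step 6
Reactants: 10 tert‑butyl 2‑[(1R,3S,6R)‑1,6‑dimethyl‑3‑(2‑methyl‑5‑oxopentan‑2‑yl)‑2‑oxocyclohexyl]acetate
Product: 11 tert‑butyl 2‑(Dec)acetate
Conditions: TiCl3(DME)1.5, Zn–Cu couple, DME, reflux; slow addition of 10 (high dilution)
Reagents that add atoms: none
Why: Intramolecular McMurry coupling joins the aldehyde carbon to the hindered ketone carbon to close ring A as a six‑membered ring with the alkene regiospecifically at C8=C8a, using no base that could epimerise C4a and offering the ester no favourable ring size.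

Step 7
Reactants: 11 tert‑butyl 2‑(Dec)acetate
Product: 12 2‑(Dec)ethan‑1‑ol
Conditions: LiAlH4, Et2O, 0 °C → rt; aqueous work‑up
Reagents that add atoms: none
Why: Hydride reduction of the ester to the primary alcohol is routine and does not touch the isolated trisubstituted alkene.

Step 8
Reactants: 12 2‑(Dec)ethan‑1‑ol
Product: 13 2‑(Dec)acetaldehyde
Conditions: Dess–Martin periodinane, pyridine, CH2Cl2, 0 °C → rt
Reagents that add atoms: none
Why: Dess–Martin oxidation stops at the aldehyde, which has a quaternary β‑carbon and no stereocentre that could epimerise.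

Step 9
Reactants: 14 (4R)‑4‑benzyl‑1,3‑oxazolidin‑2‑one; 15 pent‑4‑enoyl chloride
Product: 17 (4R)‑4‑benzyl‑3‑(pent‑4‑enoyl)‑1,3‑oxazolidin‑2‑one, via N‑lithio oxazolidinone 16 (not isolated)
Conditions: n‑BuLi, THF, −78 °C; 15, −78 → 0 °C
Reagents that add atoms: none
Why: N‑acylation of the lithiated Evans auxiliary with an acid chloride is a standard high‑yielding imide formation.

Step 10
Reactants: 13 2‑(Dec)acetaldehyde; 17 (4R)‑4‑benzyl‑3‑(pent‑4‑enoyl)‑1,3‑oxazolidin‑2‑one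
Product: 19 (4R)‑4‑benzyl‑3‑[(2R,3S)‑4‑(Dec)‑3‑hydroxy‑2‑(prop‑2‑en‑1‑yl)butanoyl]‑1,3‑oxazolidin‑2‑one, via dibutylboron Z‑enolate 18 (not isolated)
Conditions: 17 (1.3 equiv), Bu2BOTf, i‑Pr2NEt, CH2Cl2, −78 → 0 °C; 13, −78 → 0 °C; pH 7 buffer, MeOH, 30% H2O2, 0 °C
Reagents that add atoms: none
Why: In this Evans syn‑aldol reaction the Z boron enolate reacts through a closed Zimmerman–Traxler chair with the benzyl group of the (R)‑auxiliary shielding one face, so the bond joining the two fragments forms with (2R) configuration at the carbon that becomes the side‑chain stereocentre (the 3S hydroxyl is removed later).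

Step 11
Reactants: 19 (4R)‑4‑benzyl‑3‑[(2R,3S)‑4‑(Dec)‑3‑hydroxy‑2‑(prop‑2‑en‑1‑yl)butanoyl]‑1,3‑oxazolidin‑2‑one
Product: 20 (2S,3S)‑4‑(Dec)‑2‑(prop‑2‑en‑1‑yl)butane‑1,3‑diol
Conditions: LiBH4, MeOH (1 equiv), THF, 0 °C
Reagents that add atoms: none
Why: Reductive cleavage of the N‑acyl oxazolidinone turns the imide carbonyl into the CH2OH group without touching the α‑stereocentre and returns the auxiliary.

Step 12
Reactants: 20 (2S,3S)‑4‑(Dec)‑2‑(prop‑2‑en‑1‑yl)butane‑1,3‑diol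
Product: 21 (2S,3S)‑3‑({[tert‑butyl(dimethyl)silyl]oxy}methyl)‑1‑(Dec)hex‑5‑en‑2‑ol
Conditions: TBSCl (1.05 equiv), imidazole, CH2Cl2, −20 → 0 °C
Reagents that add atoms: tert‑butyl(chloro)dimethylsilane, CC(C)(C)[Si](C)(C)Cl
Why: Silyl ether formation is strongly selective for the primary over the hindered secondary hydroxyl.

Step 13
Reactants: 21 (2S,3S)‑3‑({[tert‑butyl(dimethyl)silyl]oxy}methyl)‑1‑(Dec)hex‑5‑en‑2‑ol
Product: 22 O‑[(2S,3S)‑3‑({[tert‑butyl(dimethyl)silyl]oxy}methyl)‑1‑(Dec)hex‑5‑en‑2‑yl] 1H‑imidazole‑1‑carbothioate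
Conditions: 1,1'‑thiocarbonyldiimidazole, DMAP (cat.), ClCH2CH2Cl, 70 °C
Reagents that add atoms: 1,1'‑thiocarbonyldiimidazole, S=C(n1ccnc1)n1ccnc1
Why: Thioacylation under neutral conditions activates the secondary alcohol for radical deoxygenation (first half of the Barton–McCombie sequence).

Step 14
Reactants: 22 O‑[(2S,3S)‑3‑({[tert‑butyl(dimethyl)silyl]oxy}methyl)‑1‑(Dec)hex‑5‑en‑2‑yl] 1H‑imidazole‑1‑carbothioate
Product: 23 tert‑butyl({(2S)‑2‑[2‑(Dec)ethyl]pent‑4‑en‑1‑yl}oxy)dimethylsilane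
Conditions: Bu3SnH, AIBN (cat.), toluene, 100 °C
Reagents that add atoms: none
Why: Barton–McCombie deoxygenation replaces C–O by C–H through a secondary radical that has no fast cyclisation or fragmentation path, and the adjacent stereocentre is not involved.

Step 15
Reactants: 24 prop‑2‑en‑1‑amine; 25 3‑methylbutanal
Product: 27 N‑(3‑methylbutyl)prop‑2‑en‑1‑amine, via N‑allyl imine 26 (not isolated)
Conditions: MeOH, rt; NaBH4, 0 °C
Reagents that add atoms: none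
Why: Reductive amination gives the secondary amine cleanly without over‑alkylation.

Step 16
Reactants: 27 N‑(3‑methylbutyl)prop‑2‑en‑1‑amine
Product: 28 N‑(3‑methylbutyl)‑N‑(prop‑2‑en‑1‑yl)prop‑2‑enamide
Conditions: acryloyl chloride, Et3N, CH2Cl2, 0 °C
Reagents that add atoms: acryloyl chloride, C=CC(=O)Cl
Why: N‑acylation of a secondary amine with an acid chloride is fast and clean at low temperature.

Step 17
Reactants: 28 N‑(3‑methylbutyl)‑N‑(prop‑2‑en‑1‑yl)prop‑2‑enamide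
Product: 29 1‑(3‑methylbutyl)‑1,5‑dihydro‑2H‑pyrrol‑2‑one
Conditions: second‑generation Grubbs catalyst RuCl2(=CHPh)(H2IMes)(PCy3) (2 mol%), CH2Cl2, 40 °C
Reagents that add atoms: none
Why: Ring‑closing metathesis of an N‑allyl acrylamide forms the five‑membered lactam with the alkene fixed in the endocyclic conjugated position, driven by loss of ethene.

Step 18
Reactants: 29 1‑(3‑methylbutyl)‑1,5‑dihydro‑2H‑pyrrol‑2‑one
Product: 31 3‑bromo‑1‑(3‑methylbutyl)‑1,5‑dihydro‑2H‑pyrrol‑2‑one, via trans‑dibromide 30 (not isolated)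
Conditions: Br2, CH2Cl2, 0 °C; Et3N, 0 °C → rt
Reagents that add atoms: bromine, BrBr
Why: Bromine addition followed by base‑induced loss of HBr (the α‑proton is the acidic one) is the standard bromination–dehydrobromination route to an α‑bromo unsaturated carbonyl compound.

Step 19
Reactants: 23 tert‑butyl({(2S)‑2‑[2‑(Dec)ethyl]pent‑4‑en‑1‑yl}oxy)dimethylsilane; 31 3‑bromo‑1‑(3‑methylbutyl)‑1,5‑dihydro‑2H‑pyrrol‑2‑one
Product: 33 3‑[(4R)‑4‑({[tert‑butyl(dimethyl)silyl]oxy}methyl)‑6‑(Dec)hexyl]‑1‑(3‑methylbutyl)‑1,5‑dihydro‑2H‑pyrrol‑2‑one, via B‑alkyl‑9‑BBN 32 (not isolated)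
Conditions: 9‑BBN dimer, THF, 0 °C → rt; then 31, PdCl2(dppf) (5 mol%), AsPh3, Cs2CO3, DMF–H2O, rt → 45 °C
Reagents that add atoms: none
Why: Hydroboration with 9‑BBN is selective for the monosubstituted alkene over the hindered ring alkene, and the B‑alkyl Suzuki–Miyaura coupling joins the primary alkylborane to the activated vinyl bromide without moving the lactam double bond.

Step 20
Reactants: 33 3‑[(4R)‑4‑({[tert‑butyl(dimethyl)silyl]oxy}methyl)‑6‑(Dec)hexyl]‑1‑(3‑methylbutyl)‑1,5‑dihydro‑2H‑pyrrol‑2‑one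
Product: 34 3‑[(4R)‑6‑(Dec)‑4‑(hydroxymethyl)hexyl]‑1‑(3‑methylbutyl)‑1,5‑dihydro‑2H‑pyrrol‑2‑one
Conditions: HF·pyridine, pyridine, THF, 0 °C → rt
Reagents that add atoms: none
Why: Fluoride‑mediated desilylation under buffered conditions frees the primary alcohol without affecting the unsaturated lactam or the trisubstituted alkene.

Step 21
Reactants: 34 3‑[(4R)‑6‑(Dec)‑4‑(hydroxymethyl)hexyl]‑1‑(3‑methylbutyl)‑1,5‑dihydro‑2H‑pyrrol‑2‑one
Product: 36 (2R)‑4‑(Dec)‑2‑{3‑[1‑(3‑methylbutyl)‑2‑oxo‑2,5‑dihydro‑1H‑pyrrol‑3‑yl]propyl}butyl hydrogen sulfate (CNP0218721.1), via pyridinium sulfate salt 35 (not isolated)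
Conditions: SO3·pyridine (3 equiv), pyridine, rt; then sulfonic acid cation‑exchange resin (H+ form), MeOH–H2O, 0 °C
Reagents that add atoms: sulfur trioxide–pyridine complex, [O-]S(=O)(=O)[n+]1ccccc1
Why: O‑sulfation of the primary alcohol with the mild SO3·pyridine complex followed by cold cation exchange gives the hydrogen sulfate without acid‑promoted alkene migration.

**Compound list**
1 | (R)‑(+)‑pulegone, (5R)‑5‑methyl‑2‑(propan‑2‑ylidene)cyclohexan‑1‑one | C[C@@H]1CCC(=C(C)C)C(=O)C1 | starting material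
2 | bromomagnesium (5R)‑5‑methyl‑2‑(2‑methylhex‑5‑en‑2‑yl)cyclohex‑1‑en‑1‑olate | C[C@@H]1CCC(C(C)(C)CCC=C)=C(O[Mg]Br)C1 | intermediate
3 | (5R)‑5‑methyl‑2‑(2‑methylhex‑5‑en‑2‑yl)cyclohexan‑1‑one, C2 epimer mixture | C[C@@H]1CCC(C(C)(C)CCC=C)C(=O)C1 | intermediate
4 | (2S,5R)‑5‑methyl‑2‑(2‑methylhex‑5‑en‑2‑yl)cyclohexan‑1‑one | C[C@@H]1CC[C@@H](C(C)(C)CCC=C)C(=O)C1 | intermediate
5 | lithium (3R,6S)‑3‑methyl‑6‑(2‑methylhex‑5‑en‑2‑yl)cyclohex‑1‑en‑1‑olate | [Li]OC1=C[C@H](C)CC[C@H]1C(C)(C)CCC=C | intermediate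
6 | (2S,5R)‑5,6‑dimethyl‑2‑(2‑methylhex‑5‑en‑2‑yl)cyclohexan‑1‑one, C6 epimer mixture | CC1C(=O)[C@H](C(C)(C)CCC=C)CC[C@H]1C | intermediate
7 | lithium (3R,6S)‑2,3‑dimethyl‑6‑(2‑methylhex‑5‑en‑2‑yl)cyclohex‑1‑en‑1‑olate | [Li]OC1=C(C)[C@H](C)CC[C@H]1C(C)(C)CCC=C | intermediate
8 | tert‑butyl 2‑[(1R,3S,6R)‑1,6‑dimethyl‑3‑(2‑methylhex‑5‑en‑2‑yl)‑2‑oxocyclohexyl]acetate | CC(C)(C)OC(=O)C[C@@]1(C)C(=O)[C@H](C(C)(C)CCC=C)CC[C@H]1C | intermediate
9 | tert‑butyl 2‑[(1R,3S,6R)‑1,6‑dimethyl‑3‑[2‑methyl‑4‑(1,2,4‑trioxolan‑3‑yl)butan‑2‑yl]‑2‑oxocyclohexyl]acetate | CC(C)(C)OC(=O)C[C@@]1(C)C(=O)[C@H](C(C)(C)CCC2OCOO2)CC[C@H]1C | intermediate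
10 | tert‑butyl 2‑[(1R,3S,6R)‑1,6‑dimethyl‑3‑(2‑methyl‑5‑oxopentan‑2‑yl)‑2‑oxocyclohexyl]acetate | CC(C)(C)OC(=O)C[C@@]1(C)C(=O)[C@H](C(C)(C)CCC=O)CC[C@H]1C | intermediate
11 | tert‑butyl 2‑[(1R,2R,4aS)‑1,2,5,5‑tetramethyl‑1,2,3,4,4a,5,6,7‑octahydronaphthalen‑1‑yl]acetate | CC(C)(C)OC(=O)C[C@@]1(C)C2=CCCC(C)(C)[C@@H]2CC[C@H]1C | intermediate
12 | 2‑[(1R,2R,4aS)‑1,2,5,5‑tetramethyl‑1,2,3,4,4a,5,6,7‑octahydronaphthalen‑1‑yl]ethan‑1‑ol | OCC[C@@]1(C)C2=CCCC(C)(C)[C@@H]2CC[C@H]1C | intermediate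
13 | 2‑[(1R,2R,4aS)‑1,2,5,5‑tetramethyl‑1,2,3,4,4a,5,6,7‑octahydronaphthalen‑1‑yl]acetaldehyde | O=CC[C@@]1(C)C2=CCCC(C)(C)[C@@H]2CC[C@H]1C | intermediate
14 | (4R)‑4‑benzyl‑1,3‑oxazolidin‑2‑one | O=C1N[C@H](Cc2ccccc2)CO1 | starting material
15 | pent‑4‑enoyl chloride | C=CCCC(Cl)=O | starting material
16 | lithium (4R)‑4‑benzyl‑2‑oxo‑1,3‑oxazolidin‑3‑ide | [Li]N1[C@H](Cc2ccccc2)COC1=O | intermediate
17 | (4R)‑4‑benzyl‑3‑(pent‑4‑enoyl)‑1,3‑oxazolidin‑2‑one | C=CCCC(=O)N1[C@H](Cc2ccccc2)COC1=O | intermediate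
18 | dibutyl{[(1Z)‑1‑[(4R)‑4‑benzyl‑2‑oxo‑1,3‑oxazolidin‑3‑yl]penta‑1,4‑dien‑1‑yl]oxy}borane | CCCCB(CCCC)O/C(=C\CC=C)N1[C@H](Cc2ccccc2)COC1=O | intermediate
19 | (4R)‑4‑benzyl‑3‑[(2R,3S)‑4‑(Dec)‑3‑hydroxy‑2‑(prop‑2‑en‑1‑yl)butanoyl]‑1,3‑oxazolidin‑2‑one | C=CC[C@H]([C@@H](O)C[C@@]1(C)C2=CCCC(C)(C)[C@@H]2CC[C@H]1C)C(=O)N1[C@H](Cc2ccccc2)COC1=O | intermediate
20 | (2S,3S)‑4‑(Dec)‑2‑(prop‑2‑en‑1‑yl)butane‑1,3‑diol | C=CC[C@H]([C@@H](O)C[C@@]1(C)C2=CCCC(C)(C)[C@@H]2CC[C@H]1C)CO | intermediate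
21 | (2S,3S)‑3‑({[tert‑butyl(dimethyl)silyl]oxy}methyl)‑1‑(Dec)hex‑5‑en‑2‑ol | C=CC[C@H]([C@@H](O)C[C@@]1(C)C2=CCCC(C)(C)[C@@H]2CC[C@H]1C)CO[Si](C)(C)C(C)(C)C | intermediate
22 | O‑[(2S,3S)‑3‑({[tert‑butyl(dimethyl)silyl]oxy}methyl)‑1‑(Dec)hex‑5‑en‑2‑yl] 1H‑imidazole‑1‑carbothioate | C=CC[C@H]([C@@H](OC(=S)n1ccnc1)C[C@@]1(C)C2=CCCC(C)(C)[C@@H]2CC[C@H]1C)CO[Si](C)(C)C(C)(C)C | intermediate
23 | tert‑butyl({(2S)‑2‑[2‑(Dec)ethyl]pent‑4‑en‑1‑yl}oxy)dimethylsilane | C=CC[C@H](CC[C@@]1(C)C2=CCCC(C)(C)[C@@H]2CC[C@H]1C)CO[Si](C)(C)C(C)(C)C | intermediate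
24 | prop‑2‑en‑1‑amine (allylamine) | C=CCN | starting material
25 | 3‑methylbutanal | CC(C)CC=O | starting material
26 | (E)‑3‑methyl‑N‑(prop‑2‑en‑1‑yl)butan‑1‑imine | CC(C)C/C=N/CC=C | intermediate
27 | N‑(3‑methylbutyl)prop‑2‑en‑1‑amine | CC(C)CCNCC=C | intermediate
28 | N‑(3‑methylbutyl)‑N‑(prop‑2‑en‑1‑yl)prop‑2‑enamide | CC(C)CCN(CC=C)C(=O)C=C | intermediate
29 | 1‑(3‑methylbutyl)‑1,5‑dihydro‑2H‑pyrrol‑2‑one | CC(C)CCN1CC=CC1=O | intermediate
30 | trans‑3,4‑dibromo‑1‑(3‑methylbutyl)pyrrolidin‑2‑one (racemic) | CC(C)CCN1CC(Br)C(Br)C1=O | intermediate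
31 | 3‑bromo‑1‑(3‑methylbutyl)‑1,5‑dihydro‑2H‑pyrrol‑2‑one | CC(C)CCN1CC=C(Br)C1=O | intermediate
32 | 9‑[(4R)‑4‑({[tert‑butyl(dimethyl)silyl]oxy}methyl)‑6‑(Dec)hexyl]‑9‑borabicyclo[3.3.1]nonane | C1CCC2CCCC1B2CCC[C@H](CC[C@@]3(C)C4=CCCC(C)(C)[C@@H]4CC[C@H]3C)CO[Si](C)(C)C(C)(C)C | intermediate
33 | 3‑[(4R)‑4‑({[tert‑butyl(dimethyl)silyl]oxy}methyl)‑6‑(Dec)hexyl]‑1‑(3‑methylbutyl)‑1,5‑dihydro‑2H‑pyrrol‑2‑one | CC(C)CCN1CC=C(CCC[C@H](CC[C@@]2(C)C3=CCCC(C)(C)[C@@H]3CC[C@H]2C)CO[Si](C)(C)C(C)(C)C)C1=O | intermediate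
34 | 3‑[(4R)‑6‑(Dec)‑4‑(hydroxymethyl)hexyl]‑1‑(3‑methylbutyl)‑1,5‑dihydro‑2H‑pyrrol‑2‑one | CC(C)CCN1CC=C(CCC[C@H](CC[C@@]2(C)C3=CCCC(C)(C)[C@@H]3CC[C@H]2C)CO)C1=O | intermediate
35 | pyridinium (2R)‑4‑(Dec)‑2‑{3‑[1‑(3‑methylbutyl)‑2‑oxo‑2,5‑dihydro‑1H‑pyrrol‑3‑yl]propyl}butyl sulfate | CC(C)CCN1CC=C(CCC[C@H](CC[C@@]2(C)C3=CCCC(C)(C)[C@@H]3CC[C@H]2C)COS(=O)(=O)[O-])C1=O.c1cc[nH+]cc1 | intermediate
36 | (2R)‑4‑(Dec)‑2‑{3‑[1‑(3‑methylbutyl)‑2‑oxo‑2,5‑dihydro‑1H‑pyrrol‑3‑yl]propyl}butyl hydrogen sulfate (CNP0218721.1) | CC(C)CCN1CC=C(CCC[C@H](CC[C@@]2(C)C3=CCCC(C)(C)[C@@H]3CC[C@H]2C)COS(=O)(=O)O)C1=O | target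

**Totals and risks**
Total steps: 21 (all fragment syntheses included). Longest linear sequence: 16 steps (steps 1–8, 10–14, 19–21).

Most likely to fail:

- **Step 4 (second enolisation and alkylation).** The base may not discriminate cleanly between the two tertiary α‑hydrogens, or proton transfer may compete, and the facial preference is predicted rather than proven. The fallback sets out from ketone 4 and comes back at keto ester 8. The kinetic enolate of 4 is trapped with dimethyl(methylidene)ammonium iodide (Mannich reaction) to give the Mannich base F1. Quaternisation with MeI and elimination with NaHCO3 give the 2‑methylidene ketone F2. Conjugate reduction with LiBH(s‑Bu)3 at −78 °C then produces enolate 7 regiospecifically, and tert‑butyl bromoacetate/DMPU gives 8. This removes the regiochemical question; the facial bias is unchanged.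

- **Step 6 (McMurry ring closure onto a very hindered ketone).** The coupling may stall at the pinacol stage, or the ester may suffer. The fallback sets out from keto aldehyde 10 and comes back at 11. SmI2‑mediated pinacol cyclisation (THF, t‑BuOH, −78 °C) gives the cis‑diol F3. 1,1'‑Thiocarbonyldiimidazole in hot toluene gives the cyclic thionocarbonate F4. Heating in P(OMe)3 (Corey–Winter olefination) then gives alkene 11.

- **Step 19 (B‑alkyl Suzuki coupling with the base‑sensitive bromolactam).** Protodebromination or β‑hydride elimination may dominate. The fallback sets out from alkene 23 and comes back at 33, building the lactam on the chain instead. Hydroboration–oxidation (9‑BBN; NaOH, H2O2) gives the primary alcohol F5, and PPh3, I2, imidazole gives the iodide F6. Amine 27 is coupled with (diethoxyphosphoryl)acetic acid (carbodiimide) to give the phosphonoacetamide F7. Its sodium salt (NaH, THF–DMF) is alkylated with F6 to give the alkylated phosphonate F8. Horner–Wadsworth–Emmons methylenation with aqueous formaldehyde and K2CO3 gives the 2‑methylidene amide F9. Ring‑closing metathesis with the ruthenium catalyst of step 17 closes the lactam and gives 33.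

**Further compounds**
F1 | step 4 | (3R,6S)‑2‑[(dimethylamino)methyl]‑3‑methyl‑6‑(2‑methylhex‑5‑en‑2‑yl)cyclohexan‑1‑one (C2 epimers) | CN(C)CC1C(=O)[C@H](C(C)(C)CCC=C)CC[C@H]1C
F2 | step 4 | (3R,6S)‑3‑methyl‑2‑methylidene‑6‑(2‑methylhex‑5‑en‑2‑yl)cyclohexan‑1‑one | C=C1C(=O)[C@H](C(C)(C)CCC=C)CC[C@H]1C
F3 | step 6 | tert‑butyl 2‑[(1R,2R,4aS)‑8,8a‑dihydroxy‑1,2,5,5‑tetramethyldecahydronaphthalen‑1‑yl]acetate (8,8a‑cis diol, carbinol configurations not assigned) | CC(C)(C)OC(=O)C[C@@]1(C)C2(O)C(O)CCC(C)(C)[C@@H]2CC[C@H]1C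
F4 | step 6 | cyclic thionocarbonate of diol F3 (1,3‑dioxolane‑2‑thione fused at C8–C8a) | CC(C)(C)OC(=O)C[C@@]1(C)C23OC(=S)OC2CCC(C)(C)[C@@H]3CC[C@H]1C
F5 | step 19 | (4S)‑4‑({[tert‑butyl(dimethyl)silyl]oxy}methyl)‑6‑(Dec)hexan‑1‑ol | OCCC[C@H](CC[C@@]1(C)C2=CCCC(C)(C)[C@@H]2CC[C@H]1C)CO[Si](C)(C)C(C)(C)C
F6 | step 19 | tert‑butyl({(2S)‑2‑[2‑(Dec)ethyl]‑5‑iodopentyl}oxy)dimethylsilane | ICCC[C@H](CC[C@@]1(C)C2=CCCC(C)(C)[C@@H]2CC[C@H]1C)CO[Si](C)(C)C(C)(C)C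
F7 | step 19 | diethyl {2‑[(3‑methylbutyl)(prop‑2‑en‑1‑yl)amino]‑2‑oxoethyl}phosphonate | CCOP(=O)(OCC)CC(=O)N(CC=C)CCC(C)C
F8 | step 19 | diethyl [(6R)‑6‑({[tert‑butyl(dimethyl)silyl]oxy}methyl)‑8‑(Dec)‑1‑[(3‑methylbutyl)(prop‑2‑en‑1‑yl)amino]‑1‑oxooctan‑2‑yl]phosphonate (C2 epimers) | CCOP(=O)(OCC)C(CCC[C@H](CC[C@@]1(C)C2=CCCC(C)(C)[C@@H]2CC[C@H]1C)CO[Si](C)(C)C(C)(C)C)C(=O)N(CC=C)CCC(C)C
F9 | step 19 | (6R)‑6‑({[tert‑butyl(dimethyl)silyl]oxy}methyl)‑8‑(Dec)‑N‑(3‑methylbutyl)‑2‑methylidene‑N‑(prop‑2‑en‑1‑yl)octanamide | C=C(CCC[C@H](CC[C@@]1(C)C2=CCCC(C)(C)[C@@H]2CC[C@H]1C)CO[Si](C)(C)C(C)(C)C)C(=O)N(CC=C)CCC(C)C
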